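**Retrosynthetic overview**
- The C9–C11 bond is cut last (Negishi coupling of a ring-B enol triflate with a side-chain alkylzinc). Both acetates are retrons for Baeyer–Villiger oxidation of methyl ketones: C7–OAc comes from the isopropenyl group of (R)-carvone, and C15–OAc from the methyl-bearing ring carbon of an isoprene/acrylate Diels–Alder adduct that also sets C13.
- Ring B is present from the start, because carvone supplies C5–C10, the C10 methyl and the C7 stereocentre. Ring A is formed second, by ring-closing metathesis (C2=C3) of a C10-allyl and a C5-(1,1-dimethylallyl) group, followed by hydrogenation.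
- Both groups are installed in one operation. An anionic oxy-Cope shift of the C9 prenyl carbinol forms C4–C5, and allylation of the enolate it releases forms C1–C10.
- Enabling feature: in ring B the sp2 carbon C9 lies 1,3 to C5 across the methyl-bearing C10, so C9–C10–C5 is a latent 2-methylcyclohex-2-enone. C4 is a gem-dimethyl carbon, which is the tertiary end of a prenyl group. A prenyl group placed on C9 can therefore migrate suprafacially to C5, and the trans ring fusion (C10-CH3 β, H-5 α) is the anti outcome of adding the two carbon groups one after the other.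

Key step: step 2

Assumption: labdane numbering is used throughout (decalin C1–C10, side chain C11–C16; α is the face of H-5, β the face of the C10 methyl). The oxirane carbon of the masked isopropenyl group is carried as a mixture of epimers and C8 of the methylated ketone is drawn as the equatorial epimer, because both centres are erased later.

Step 1
Reactants: 1 (R)-(−)-carvone; 2 prenyl chloride
Product: 3 (1R,5R)-2-methyl-1-(3-methylbut-2-en-1-yl)-5-(prop-1-en-2-yl)cyclohex-2-en-1-ol (prenyl β at C9 and trans to the isopropenyl group; OH α)
Conditions: BaI2, lithium biphenylide (2 equiv), THF, rt; 2, −78 °C; then 1, −78 °C; aq NH4Cl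
Reagents that add atoms: none
Why: This is the 1,2-addition of an allylic barium reagent, which bonds through its unsubstituted α-terminus and attacks enones at the carbonyl carbon; axial approach to the half-chair of 1, anti to the pseudo-equatorial isopropenyl group at C7, should put the prenyl group on the β-face of C9, and a minor C9 epimer would be removed by chromatography.

Step 2
Reactants: 3 prenyl carbinol; 4 allyl bromide
Product: 7 (2S,3S,5R)-2-allyl-2-methyl-3-(2-methylbut-3-en-2-yl)-5-(prop-1-en-2-yl)cyclohexan-1-one, via potassium alkoxide 5 (not isolated), via potassium enolate 6 (not isolated)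
Conditions: KH (1.1 equiv), 18-crown-6 (1.1 equiv), THF, 0 → 66 °C; cool to −78 °C, 4 (3 equiv), → 0 °C
Reagents that add atoms: none
Why: KH/18-crown-6 turns 3 into the dissociated alkoxide 5, whose 3-oxido-1,5-diene array C5=C10–C9(O−)–CH2–CH=C(CH3)2 undergoes an anionic oxy-Cope [3,3]-shift that trades the C9–CH2 bond for the C4–C5 bond and releases the regiodefined tetrasubstituted enolate 6, which 4 then alkylates at C10 (SN2) to form C1–C10 in the same flask. The closest known reaction type is the tandem anionic oxy-Cope rearrangement/enolate alkylation of 1-allylcyclohex-2-en-1-ols, the sigmatropic counterpart of conjugate addition–enolate trapping on a 2-methylcyclohexenone. The step closes no ring: ring B is that of carvone, and the two vinyl groups laid down here are joined to give ring A in step 4. C5 is controlled by the suprafacial course of the shift, which passes the β-orientation of the C9–prenyl bond (itself set by C7 of carvone) to the new C5–C4 bond so that H-5 is α, while C4 becomes quaternary but is not stereogenic. C10 is controlled by the new 1,1-dimethylallyl group, which A(1,2) strain with the C10 methyl holds pseudo-axial on the β-face, so 4 enters axially from the α-face and gives the anti relation of C4 and C1 that becomes the trans ring fusion, a relation that a tethered closure or a cycloaddition on this ring could not deliver. The step needs transfer of the tertiary prenyl terminus (secured by the six-atom cyclic array) and C10–C-allylation rather than O- or C8-allylation (secured by a soft, reactive halide in excess at low temperature and by an enolate formed regiospecifically without a proton source).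

Step 3
Reactants: 7 triene ketone
Product: 8 (2S,3S,5R)-2-allyl-2-methyl-3-(2-methylbut-3-en-2-yl)-5-(2-methyloxiran-2-yl)cyclohexan-1-one (epimers at the oxirane carbon)
Conditions: mCPBA (1.0 equiv), NaHCO3, CH2Cl2, 0 °C
Reagents that add atoms: mCPBA, OOC(=O)c1cccc(Cl)c1
Why: In this Prilezhaev epoxidation the 1,1-disubstituted isopropenyl alkene is much more nucleophilic than the two monosubstituted vinyl groups (one of them neopentylic) and the hindered ketone oxidises far more slowly, so one equivalent of peracid should mask only the isopropenyl group against the later metathesis and hydrogenation.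

Step 4
Reactants: 8 epoxy diene ketone
Product: 9 (3R,4aS,8aS)-5,5,8a-trimethyl-3-(2-methyloxiran-2-yl)-3,4,4a,5,8,8a-hexahydronaphthalen-1(2H)-one (trans-fused; C2=C3 alkene)
Conditions: (H2IMes)(PCy3)Cl2Ru=CHPh (5 mol %), CH2Cl2 (5 mM), 40 °C
Reagents that add atoms: none
Why: Ring-closing metathesis initiates at the unhindered allyl group and closes on the neopentylic vinyl group through the chair with both chains equatorial, so the trans C5/C10 relation set in step 2 is carried unchanged into a trans-fused cyclohexene.

Step 5
Reactants: 9 octalone
Product: 10 (3R,4aS,8aS)-5,5,8a-trimethyl-3-(2-methyloxiran-2-yl)octahydronaphthalen-1(2H)-one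
Conditions: H2 (1 atm), 10% Pd/C, EtOAc, rt
Reagents that add atoms: none
Why: Heterogeneous hydrogenation saturates the only alkene (cis-disubstituted C2=C3); the aliphatic oxirane and the ketone are not reduced under these mild neutral conditions and no stereocentre is created.

Step 6
Reactants: 10 decalone
Product: 12 (2R,3R,4aS,8aS)-2,5,5,8a-tetramethyl-3-(2-methyloxiran-2-yl)octahydronaphthalen-1(2H)-one, via lithium enolate 11 (not isolated)
Conditions: LDA, THF, −78 °C; MeI, −78 → 0 °C
Reagents that add atoms: iodomethane, CI
Why: This is an enolate alkylation in which C8 is the only enolisable position (C10 is quaternary); the equatorial 8α-methyl epimer is the more stable one, and either C8 epimer is acceptable because step 7 makes C8 sp2.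

Step 7
Reactants: 12 methyl decalone
Product: 14 (3R,4aS,8aS)-2,5,5,8a-tetramethyl-3-(2-methyloxiran-2-yl)-3,4,4a,5,6,7,8,8a-octahydronaphthalen-1-yl trifluoromethanesulfonate, via potassium enolate 13 (not isolated)
Conditions: KHMDS, THF, −78 → 0 °C; PhNTf2, 0 °C → rt; aq NH4Cl
Reagents that add atoms: N-phenylbis(trifluoromethanesulfonimide), O=S(=O)(N(c1ccccc1)S(=O)(=O)C(F)(F)F)C(F)(F)F
Why: O-Triflation of the single possible enolate, as practised on 2,2,6-trisubstituted cyclohexanones, fixes the tetrasubstituted C8=C9 double bond regiospecifically, converges both C8 epimers and leaves an electron-poor alkene that tolerates the two oxidations that follow.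

Step 8
Reactants: 14 epoxy enol triflate
Product: 16 (3R,4aS,8aS)-3-acetyl-2,5,5,8a-tetramethyl-3,4,4a,5,6,7,8,8a-octahydronaphthalen-1-yl trifluoromethanesulfonate, via vicinal diol 15 (not isolated)
Conditions: H5IO6 (1.5 equiv), THF–H2O, 0 °C → rt
Reagents that add atoms: water, O
Why: Periodic acid opens the 2,2-disubstituted oxirane with water at its tertiary carbon and cleaves the resulting diol (Malaprade-type cleavage), so both oxirane epimers converge on one methyl ketone; the 7α (pseudo-axial) acetyl group is the epimer favoured by A(1,2) strain with the C8 methyl and should not epimerise.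

Step 9
Reactants: 16 acetyl enol triflate
Product: 17 (3R,4aS,8aS)-3-acetoxy-2,5,5,8a-tetramethyl-3,4,4a,5,6,7,8,8a-octahydronaphthalen-1-yl trifluoromethanesulfonate (7α-acetate)
Conditions: mCPBA, NaHCO3, CH2Cl2, rt, dark
Reagents that add atoms: mCPBA, OOC(=O)c1cccc(Cl)c1
Why: In this Baeyer–Villiger oxidation the secondary C7 migrates in preference to methyl and with retention, which turns the carvone stereocentre directly into the 7α-acetate, while the triflate-deactivated alkene is not epoxidised.

Step 10
Reactants: 18 isoprene; 19 2,2,2-trifluoroethyl acrylate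
Product: 20 2,2,2-trifluoroethyl (R)-4-methylcyclohex-3-ene-1-carboxylate
Conditions: (S)-B-(o-tolyl)oxazaborolidine from (S)-α,α-diphenylprolinol (10 mol %), Tf2NH (9 mol %), neat, 23 °C
Reagents that add atoms: none
Why: In this catalytic enantioselective Diels–Alder reaction the cationic oxazaborolidinium Lewis acid activates the acrylate, enforces the "para" regiochemistry and shields one face; the (S)-catalyst gives the (R)-cyclohex-3-enecarboxylate series with simple 1,3-dienes, so it is used to set the future C13.

Step 11
Reactants: 20 trifluoroethyl ester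
Product: 21 methyl (R)-4-methylcyclohex-3-ene-1-carboxylate
Conditions: K2CO3 (cat.), MeOH, 0 °C → rt
Reagents that add atoms: methanol, CO
Why: Transesterification of the activated trifluoroethyl ester is fast under base too mild to enolise a simple cyclohexanecarboxylate, so the stereocentre is retained.

Step 12
Reactants: 21 methyl ester
Product: 24 methyl (R)-2-(2-hydroxyethyl)-5-oxohexanoate, via secondary ozonide 22 (not isolated), via keto aldehyde 23 (not isolated)
Conditions: O3, CH2Cl2, −78 °C; Me2S, → rt; NaBH(OAc)3, 0 °C → rt
Reagents that add atoms: ozone, [O-][O+]=O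
Why: Ozonolysis of the trisubstituted alkene gives two arms that differ by construction (aldehyde and methyl ketone), and triacetoxyborohydride reduces only the aldehyde; the γ-hydroxy ester is carried forward at once because it can lactonise on standing.

Step 13
Reactants: 24 hydroxy keto ester
Product: 25 methyl (R)-2-(2-bromoethyl)-5-oxohexanoate
Conditions: CBr4, PPh3, CH2Cl2, 0 °C
Reagents that add atoms: carbon tetrabromide, BrC(Br)(Br)Br
Why: The Appel reaction converts the primary alcohol into the bromide under neutral conditions faster than lactonisation, and a bromide (unlike an iodide) withstands the peracid of step 14.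

Step 14
Reactants: 25 bromo keto ester
Product: 26 methyl (R)-4-acetoxy-2-(2-bromoethyl)butanoate
Conditions: mCPBA, CF3CO2H (1 equiv), CH2Cl2, rt, dark
Reagents that add atoms: mCPBA, OOC(=O)c1cccc(Cl)c1
Why: In this acid-promoted Baeyer–Villiger oxidation of a 2-alkanone the primary alkyl group migrates in preference to methyl, which gives the C15 acetate directly; the ester, the bromide and C13 are untouched.

Step 15
Reactants: 26 acetoxy bromo ester; 17 acetoxy enol triflate
Product: 28 methyl (S)-4-acetoxy-2-{2-[(3R,4aS,8aS)-3-acetoxy-2,5,5,8a-tetramethyl-3,4,4a,5,6,7,8,8a-octahydronaphthalen-1-yl]ethyl}butanoate (target), via alkylzinc bromide 27 (not isolated)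
Conditions: 26, Zn dust, I2 (5 mol %), DMA, 80 °C; then 17, PdCl2(dppf) (5 mol %), THF–DMA, 60 °C
Reagents that add atoms: none
Why: In this Negishi alkyl–alkenyl coupling the ester-tolerant γ-carboalkoxy alkylzinc forms by direct insertion, the bidentate ligand disfavours β-hydride elimination, oxidative addition into C–OTf should outpace ionisation of the hindered allylic acetate, and no stereocentre is touched.

**Compound list**
1 | (R)-(−)-carvone | O=C1C[C@H](C(C)=C)CC=C1C | starting material
2 | prenyl chloride (1-chloro-3-methylbut-2-ene) | CC(C)=CCCl | starting material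
3 | (1R,5R)-2-methyl-1-(3-methylbut-2-en-1-yl)-5-(prop-1-en-2-yl)cyclohex-2-en-1-ol | O[C@]1(CC=C(C)C)C[C@H](C(C)=C)CC=C1C | intermediate
4 | allyl bromide | C=CCBr | starting material
5 | potassium alkoxide of 3 | [K+].[O-][C@]1(CC=C(C)C)C[C@H](C(C)=C)CC=C1C | intermediate
6 | potassium (3S,5R)-2-methyl-3-(2-methylbut-3-en-2-yl)-5-(prop-1-en-2-yl)cyclohex-1-en-1-olate | [K+].[O-]C1=C(C)[C@H](C(C)(C)C=C)C[C@@H](C(C)=C)C1 | intermediate
7 | (2S,3S,5R)-2-allyl-2-methyl-3-(2-methylbut-3-en-2-yl)-5-(prop-1-en-2-yl)cyclohexan-1-one | O=C1[C@@](C)(CC=C)[C@H](C(C)(C)C=C)C[C@@H](C(C)=C)C1 | intermediate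
8 | (2S,3S,5R)-2-allyl-2-methyl-3-(2-methylbut-3-en-2-yl)-5-(2-methyloxiran-2-yl)cyclohexan-1-one (oxirane epimers) | O=C1[C@@](C)(CC=C)[C@H](C(C)(C)C=C)C[C@@H](C2(C)CO2)C1 | intermediate
9 | (3R,4aS,8aS)-5,5,8a-trimethyl-3-(2-methyloxiran-2-yl)-3,4,4a,5,8,8a-hexahydronaphthalen-1(2H)-one | O=C1C[C@H](C3(C)CO3)C[C@H]2C(C)(C)C=CC[C@]12C | intermediate
10 | (3R,4aS,8aS)-5,5,8a-trimethyl-3-(2-methyloxiran-2-yl)octahydronaphthalen-1(2H)-one | O=C1C[C@H](C3(C)CO3)C[C@H]2C(C)(C)CCC[C@]12C | intermediate
11 | lithium enolate (C8=C9) of 10 | [Li+].[O-]C1=C[C@H](C3(C)CO3)C[C@H]2C(C)(C)CCC[C@]12C | intermediate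
12 | (2R,3R,4aS,8aS)-2,5,5,8a-tetramethyl-3-(2-methyloxiran-2-yl)octahydronaphthalen-1(2H)-one | O=C1[C@H](C)[C@H](C3(C)CO3)C[C@H]2C(C)(C)CCC[C@]12C | intermediate
13 | potassium enolate (C8=C9) of 12 | [K+].[O-]C1=C(C)[C@H](C3(C)CO3)C[C@H]2C(C)(C)CCC[C@]12C | intermediate
14 | epoxy enol triflate (7α-(2-methyloxiran-2-yl), C8=C9–OTf) | FC(F)(F)S(=O)(=O)OC1=C(C)[C@H](C3(C)CO3)C[C@H]2C(C)(C)CCC[C@]12C | intermediate
15 | vicinal diol from 14 (7α-(1,2-dihydroxypropan-2-yl)) | FC(F)(F)S(=O)(=O)OC1=C(C)[C@H](C(C)(O)CO)C[C@H]2C(C)(C)CCC[C@]12C | intermediate
16 | 7α-acetyl enol triflate | FC(F)(F)S(=O)(=O)OC1=C(C)[C@H](C(C)=O)C[C@H]2C(C)(C)CCC[C@]12C | intermediate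
17 | 7α-acetoxy enol triflate | FC(F)(F)S(=O)(=O)OC1=C(C)[C@H](OC(C)=O)C[C@H]2C(C)(C)CCC[C@]12C | intermediate
18 | isoprene | C=CC(C)=C | starting material
19 | 2,2,2-trifluoroethyl acrylate | C=CC(=O)OCC(F)(F)F | starting material
20 | 2,2,2-trifluoroethyl (R)-4-methylcyclohex-3-ene-1-carboxylate | FC(F)(F)COC(=O)[C@@H]1CCC(C)=CC1 | intermediate
21 | methyl (R)-4-methylcyclohex-3-ene-1-carboxylate | COC(=O)[C@@H]1CCC(C)=CC1 | intermediate
22 | secondary ozonide of 21 | COC(=O)[C@@H]1CCC2(C)OOC(C1)O2 | intermediate
23 | methyl (R)-5-oxo-2-(2-oxoethyl)hexanoate | COC(=O)[C@@H](CC=O)CCC(C)=O | intermediate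
24 | methyl (R)-2-(2-hydroxyethyl)-5-oxohexanoate | COC(=O)[C@@H](CCO)CCC(C)=O | intermediate
25 | methyl (R)-2-(2-bromoethyl)-5-oxohexanoate | COC(=O)[C@@H](CCBr)CCC(C)=O | intermediate
26 | methyl (R)-4-acetoxy-2-(2-bromoethyl)butanoate | COC(=O)[C@@H](CCBr)CCOC(C)=O | intermediate
27 | alkylzinc bromide from 26 | COC(=O)[C@@H](CC[Zn]Br)CCOC(C)=O | intermediate
28 | CNP0309093.1, (5S,7R,10S,13S) | COC(=O)[C@H](CCOC(C)=O)CCC1=C(C)[C@H](OC(C)=O)C[C@H]2C(C)(C)CCC[C@]12C | target

**Step count**
- Total steps: 15.
- Longest linear sequence: 10 (steps 1–9 and 15, from carvone). The side-chain branch is 6 steps long (steps 10–15).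

**Steps most likely to fail**

Step 2. Heterolytic fragmentation or a [1,3]-shift of the crowded alkoxide may outrun the [3,3]-shift, because the new bond joins a ring CH to a fully substituted carbon. Proton transfer between the enolate and the product may also divert allylation to C8. O-allylation would be less serious, since heating the allyl enol ether should return the same ketone by Claisen rearrangement.

The fallback sets out from 1 and comes back at 7, and it makes the two bonds in separate operations.
- Hosomi–Sakurai conjugate addition of prenyltrimethylsilane to 1 (TiCl4, CH2Cl2, −78 °C) proceeds by SE2′ attack through the tertiary terminus, anti to the isopropenyl group. It would give (3R,5R)-2-methyl-3-(2-methylbut-3-en-2-yl)-5-(prop-1-en-2-yl)cyclohexan-1-one F1.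
- Thermodynamic silylation (TMSCl, NaI, Et3N, MeCN) would give its tetrasubstituted trimethylsilyl enol ether F2.
- MeLi (THF, 0 °C) would release the lithium enolate, which is allylated with 4 to give 7.

Step 15. Three processes may erode the coupling: slow oxidative addition and transmetalation at a tetrasubstituted triflate flanked by the quaternary C10, β-hydride elimination of the alkylpalladium species, and ionisation of the allylic C7 acetate by Pd(0).

The fallback sets out from 14 and comes back at 28. It changes the order of events, so that no allylic acetate is present during a coupling that may need forcing.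
- 27 is coupled with the epoxy triflate 14 to give the 7α-(2-methyloxiran-2-yl) coupled ester F3.
- Periodic acid cleavage gives the 7α-acetyl coupled ester F4.
- The acetate is installed last with bis(trimethylsilyl) peroxide and catalytic TMSOTf (CH2Cl2, −40 °C). This Baeyer–Villiger variant leaves C=C bonds untouched, and it gives 28.

Step 1. Bonding through the substituted γ-terminus of the prenyl metal would lead after rearrangement to a linear prenyl group on C5. Enolisation of the enone and poor facial selectivity at C9 are further risks.

The fallback sets out from 1 and comes back at 3.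
- Allylmagnesium bromide (THF, −78 °C) has two equivalent termini, so its 1,2-addition is free of the regiochemical question. It would give (1R,5R)-1-allyl-2-methyl-5-(prop-1-en-2-yl)cyclohex-2-en-1-ol F5.
- Cross-metathesis with 2-methyl-2-butene (second-generation ruthenium carbene, 40 °C) converts only the monosubstituted alkene into the prenyl group of 3.

**Further compounds**
F1 | step 2 | (3R,5R)-2-methyl-3-(2-methylbut-3-en-2-yl)-5-(prop-1-en-2-yl)cyclohexan-1-one (C2 epimers) | O=C1C(C)[C@H](C(C)(C)C=C)C[C@@H](C(C)=C)C1
F2 | step 2 | trimethylsilyl enol ether of F1 (C1=C2) | C[Si](C)(C)OC1=C(C)[C@H](C(C)(C)C=C)C[C@@H](C(C)=C)C1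
F3 | step 15 | 7α-(2-methyloxiran-2-yl) coupled ester | COC(=O)[C@H](CCOC(C)=O)CCC1=C(C)[C@H](C3(C)CO3)C[C@H]2C(C)(C)CCC[C@]12C
F4 | step 15 | 7α-acetyl coupled ester | COC(=O)[C@H](CCOC(C)=O)CCC1=C(C)[C@H](C(C)=O)C[C@H]2C(C)(C)CCC[C@]12C
F5 | step 1 | (1R,5R)-1-allyl-2-methyl-5-(prop-1-en-2-yl)cyclohex-2-en-1-ol | O[C@]1(CC=C)C[C@H](C(C)=C)CC=C1C
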